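**Plan**

1. Retrosynthesis: the two ester C–O bonds are cut first. The seven-membered ring is then opened at C3–C4 and C1–C11, which frees C1–C2–C3 as a malondialdehyde bis-acetal and leaves a bicyclo[3.1.1]heptene in which C4 and C11 each carry a formyl group in place of one methyl. The cyclobutane is cut last by a retro ketene–alkene [2+2] to an acyclic trienoic acid.
2. Enabling feature: C1 and C3 are the carbinol carbons of a trans-1,3-diol in the seven-membered ring, and each is bonded to a fully substituted carbon that carries a methyl group (C11 of the cyclobutane, C4 = CMe2). With one methyl on each raised to CHO, C4 and C11 become the nucleophilic carbons of two aldehyde enol ethers, and CH(O)–CH2–CH(O) becomes a 1,3-bis-oxocarbenium unit.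
3. Forward order: acyclic acid → cyclobutane and cyclohexene rings together (vinylketene [2+2], step 6) → seven-membered ring (double acetal aldol, step 12) → formyl helpers reduced to methyl, auxiliaries removed, two esters, enone.
4. Stereochemistry: C7 (asymmetric vinylogous aldol) directs the cycloaddition that sets C5, C6 and C10 and is oxidised away at the end. C11 follows from the open face and the ring. C1 and C3 come from the (2R,4R)-pentanediol acetals of the linchpin.

Key step: step 12

Locants used below: C1 (carbinol carbon of the tiglate), C2 (CH2), C3 (carbinol carbon of the senecioate), C4 (CMe2), C5 (cyclobutane CH), C6 (CH next to the ketone), C7 (C=O), C8 (=CH), C9 (=C–CH3), C10 (ring-fusion CH), C11 (methyl-bearing quaternary carbon).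

Assumption: in step 6 the C7 silyloxy group takes the side of the one-carbon carbonyl bridge. If the opposite facial preference is found, the 5S enantiomer of 6 gives the same ring configuration, because C7 ends as a ketone.

Step 1
Reactants: 1 2-methylprop-2-enal; 2 (triphenylphosphoranylidene)acetaldehyde
Product: 3 (2E)-4-methylpenta-2,4-dienal
Conditions: toluene, 80 °C
Reagents that add atoms: none
Why: Wittig olefination with the stabilised formyl ylide should give the E enal, which is less electrophilic than 1, so a second homologation should stay minor.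

Step 2
Reactants: 4 methyl 3-methylbut-2-enoate
Product: 5 silyl dienol ether of 4
Conditions: LiN(i-Pr)2, THF, DMPU, −78 °C; TBSCl
Reagents that add atoms: tert-butyldimethylsilyl chloride, CC(C)(C)[Si](C)(C)Cl
Why: γ-deprotonation of the unsaturated ester and O-silylation of the dienolate (silyl ketene acetal formation) should give the 2-silyloxy diene, whose E/Z ratio is of no consequence.

Step 3
Reactants: 3 (2E)-4-methylpenta-2,4-dienal; 5 silyl dienol ether
Product: 6 methyl (2E,5R,6E)-5-hydroxy-3,8-dimethylnona-2,6,8-trienoate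
Conditions: SiCl4, chiral binaphthyldiamine-derived bisphosphoramide (5 mol %), i-Pr2NEt, CH2Cl2, −78 °C; aq. KF/NaHCO3
Reagents that add atoms: none
Why: a Lewis-base-activated, γ-selective vinylogous Mukaiyama aldol addition to the aldehyde carbonyl should give the δ-hydroxy enoate, the catalyst enantiomer being chosen to deliver the 5R carbinol (the later C7).

Step 4
Reactants: 6 hydroxy ester
Product: 7 silyl ether of 6
Conditions: TBSCl, imidazole, DMF, rt
Reagents that add atoms: tert-butyldimethylsilyl chloride, CC(C)(C)[Si](C)(C)Cl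
Why: standard silylation of the secondary allylic alcohol protects it for the ketene chemistry and leaves the stereocentre untouched.

Step 5
Reactants: 7 silyl ether ester
Product: 8 (2E,5R,6E)-5-silyloxy trienoic acid
Conditions: LiOH·H2O, THF/MeOH/H2O, 0 °C → rt; dilute HCl to pH 4
Reagents that add atoms: lithium hydroxide, [Li+].[OH-]
Why: ester saponification at low temperature should spare the silyl ether and the diene.

Step 6
Reactants: 8 trienoic acid
Product: 11 bridged cyclobutanone (bicyclo[3.1.1]hept-2-en-6-one), via acid chloride 9 (not isolated), via vinylketene 10 (not isolated)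
Conditions: 1-chloro-N,N,2-trimethylprop-1-en-1-amine, CH2Cl2, 0 °C; then slow addition to Et3N, toluene, 110 °C
Reagents that add atoms: none
Why: γ-dehydrochlorination of 9 gives the vinylketene, whose 3Z isomer (chain cis to the ketene) should undergo an intramolecular ketene–alkene [2+2] cycloaddition in the bridged sense because the diene stabilises positive charge at the distal alkene carbon; the E alkene places the isopropenyl group anti to the cyclohexene bridge and the C7 silyloxy group selects the face, which sets C5, C6 and C10.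

Step 7
Reactants: 11 cyclobutanone
Product: 12 exo-methylene compound
Conditions: Ph3PCH3Br, KOt-Bu, THF, 0 °C → rt
Reagents that add atoms: methyltriphenylphosphonium bromide, C[P+](c1ccccc1)(c1ccccc1)c1ccccc1.[Br-]
Why: Wittig methylenation of the strained cyclobutanone, which cannot enolise because both α-carbons are bridgeheads, should give the C11 methylene compound.

Step 8
Reactants: 12 bis(1,1-disubstituted alkene)
Product: 13 diol
Conditions: 9-BBN, THF, 0 °C → rt; NaOH, H2O2
Reagents that add atoms: hydrogen peroxide, OO
Why: anti-Markovnikov hydroboration–oxidation with 9-BBN should take both 1,1-disubstituted alkenes and spare the hindered trisubstituted C8=C9 alkene; the two new CH centres are lost again in step 10.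

Step 9
Reactants: 13 diol
Product: 14 dialdehyde
Conditions: Dess–Martin periodinane, NaHCO3, CH2Cl2, 0 °C → rt
Reagents that add atoms: none
Why: Dess–Martin oxidation should turn both primary alcohols into the α-branched aldehydes that serve as the activating groups on C4 and C11.

Step 10
Reactants: 14 dialdehyde
Product: 15 bis(trimethylsilyl enol ether)
Conditions: TMSOTf, Et3N, CH2Cl2, 0 °C
Reagents that add atoms: trimethylsilyl trifluoromethanesulfonate, C[Si](C)(C)OS(=O)(=O)C(F)(F)F
Why: soft enolisation and O-silylation should convert both aldehydes into silyl enol ethers whose nucleophilic carbons are C4 and C11.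

Step 11
Reactants: 16 1,1,3,3-tetramethoxypropane; 17 (2R,4R)-pentane-2,4-diol (two molecules enter the product)
Product: 18 2,2'-methylenebis[(4R,6R)-4,6-dimethyl-1,3-dioxane]
Conditions: 17 (2.2 equiv), TsOH·H2O (cat.), CH2Cl2, 4 Å molecular sieves, rt
Reagents that add atoms: (2R,4R)-pentane-2,4-diol (second equivalent of 17), C[C@@H](O)C[C@@H](C)O
Why: acid-catalysed acetal exchange, in which each acetal carbon of 16 trades its two methoxy groups for one molecule of the diol and four molecules of methanol are removed, should give the C2-symmetric bis-dioxane, a malondialdehyde dication equivalent that carries the chiral template.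

Step 12
Reactants: 15 bis(silyl enol ether); 18 chiral bis-acetal
Product: 19 tricyclic dialdehyde bis(hydroxypentyl) ether
Conditions: TiCl4, CH2Cl2, −78 °C, high dilution (0.003 M), slow addition of 15; aq. NaHCO3
Reagents that add atoms: none
Why: TiCl4 ionises one dioxane of 18 at the oxygen next to its axial methyl group and a silyl enol ether carbon (C11 or C4) attacks the acetal carbon anti to the departing oxygen; the second dioxane then ionises and is captured inside the molecule by the other enol ether, so C1–C11 and C3–C4 form in one operation and both enol ethers end as aldehydes. The closest known reaction type is the Mukaiyama-type aldol coupling of silyl enol ethers with pentanediol-derived chiral acetals under TiCl4, here run twice as a formal (4+3) annulation. The seven-membered ring closes in the second addition as a 7-(enolexo)-exo-trig attack of the tethered enol ether on the exocyclic oxocarbenium ion. C1 and C3 should both be set R by invertive opening of the (R,R)-templates; C11 takes its new bond on the face anti to the C7–C8–C9 bridge, by steric approach in an intermolecular attack and by necessity in the ring closure; the C4 centre is temporary. The step needs ring closure to outrun chain growth and the acetals to ionise before the allylic silyl ether: high dilution and −78 °C serve both, and the symmetric linchpin removes any regiochemical question.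

Step 13
Reactants: 19 dialdehyde
Product: 21 dimethyl compound, via bis(tosylhydrazone) 20 (not isolated)
Conditions: TsNHNH2, EtOH, rt; catecholborane, CHCl3, 0 °C; NaOAc·3H2O, 60 °C
Reagents that add atoms: none
Why: reduction of the tosylhydrazones with catecholborane and loss of sulfinate and dinitrogen (a mild Wolff–Kishner-type deoxygenation) should turn both formyl helpers into the C4 and C11 methyl groups, which also removes the temporary C4 stereocentre.

Step 14
Reactants: 21 bis(hydroxypentyl) ether
Product: 23 (1R,3R)-diol, via bis(oxopentyl) ether 22 (not isolated)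
Conditions: Dess–Martin periodinane, NaHCO3, CH2Cl2, rt; then K2CO3, MeOH, rt
Reagents that add atoms: none
Why: oxidation of the two auxiliary carbinols to β-alkoxy ketones followed by base-induced β-elimination (E1cB) should release both ring hydroxyls without touching C1 or C3.

Step 15
Reactants: 23 diol
Product: 24 C1 tiglate
Conditions: (E)-2-methylbut-2-enoyl chloride (1.05 equiv), pyridine, DMAP (cat.), CH2Cl2, −20 °C
Reagents that add atoms: (E)-2-methylbut-2-enoyl chloride, C/C=C(\C)C(Cl)=O
Why: nucleophile-catalysed acylation should favour the C1 hydroxyl, whose quaternary neighbour C11 has two substituents tied back in the four-membered ring, over the C3 hydroxyl beside the freely rotating CMe2 group.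

Step 16
Reactants: 24 mono-ester
Product: 25 diester
Conditions: 3-methylbut-2-enoyl chloride, pyridine, DMAP, CH2Cl2, 0 °C → rt
Reagents that add atoms: 3-methylbut-2-enoyl chloride, CC(C)=CC(Cl)=O
Why: acylation of the remaining hindered C3 hydroxyl with excess acid chloride under DMAP catalysis should install the senecioate.

Step 17
Reactants: 25 silyl ether diester
Product: 26 C7 allylic alcohol
Conditions: TBAF, AcOH, THF, rt
Reagents that add atoms: none
Why: buffered fluoride desilylation should free the C7 hydroxyl without ester cleavage or acyl migration.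

Step 18
Reactants: 26 allylic alcohol
Product: 27 target CNP0277258.1
Conditions: Dess–Martin periodinane, NaHCO3, CH2Cl2, rt
Reagents that add atoms: none
Why: Dess–Martin oxidation of the secondary allylic alcohol should give the conjugated C7 ketone and so remove the relay stereocentre.

**Compound list**

1 | 2-methylprop-2-enal | CC(=C)C=O | starting material
2 | (triphenylphosphoranylidene)acetaldehyde | O=CC=P(c1ccccc1)(c1ccccc1)c1ccccc1 | starting material
3 | (2E)-4-methylpenta-2,4-dienal | CC(=C)/C=C/C=O | intermediate
4 | methyl 3-methylbut-2-enoate | COC(=O)C=C(C)C | starting material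
5 | tert-butyl[(1-methoxy-3-methylbuta-1,3-dien-1-yl)oxy]dimethylsilane (E/Z mixture) | COC(O[Si](C)(C)C(C)(C)C)=CC(C)=C | intermediate
6 | methyl (2E,5R,6E)-5-hydroxy-3,8-dimethylnona-2,6,8-trienoate | COC(=O)/C=C(\C)C[C@@H](O)/C=C/C(C)=C | intermediate
7 | methyl (2E,5R,6E)-5-[(tert-butyldimethylsilyl)oxy]-3,8-dimethylnona-2,6,8-trienoate | COC(=O)/C=C(\C)C[C@@H](O[Si](C)(C)C(C)(C)C)/C=C/C(C)=C | intermediate
8 | (2E,5R,6E)-5-[(tert-butyldimethylsilyl)oxy]-3,8-dimethylnona-2,6,8-trienoic acid | OC(=O)/C=C(\C)C[C@@H](O[Si](C)(C)C(C)(C)C)/C=C/C(C)=C | intermediate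
9 | acid chloride of 8 | ClC(=O)/C=C(\C)C[C@@H](O[Si](C)(C)C(C)(C)C)/C=C/C(C)=C | intermediate
10 | (3Z,5S,6E)-5-silyloxy-3,8-dimethylnona-1,3,6,8-tetraen-1-one (vinylketene; the centre is unchanged from 9, the descriptor becomes S only because C4 is now an alkene carbon) | O=C=C/C(C)=C\[C@@H](O[Si](C)(C)C(C)(C)C)/C=C/C(C)=C | intermediate
11 | 4-[(tert-butyldimethylsilyl)oxy]-2-methyl-7-(prop-1-en-2-yl)bicyclo[3.1.1]hept-2-en-6-one; silyloxy carbon R (C7 of the locants above) with the silyloxy group on the side of the carbonyl bridge, isopropenyl group anti to the three-carbon bridge, ring carbons configured as C5, C6 and C10 of 27 | O=C1[C@H]2C(C)=C[C@@H](O[Si](C)(C)C(C)(C)C)[C@@H]1[C@H]2C(C)=C | intermediate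
12 | 6-methylene analogue of 11 | C=C1[C@H]2C(C)=C[C@@H](O[Si](C)(C)C(C)(C)C)[C@@H]1[C@H]2C(C)=C | intermediate
13 | diol from 12: hydroxymethyl on C11 and 1-hydroxypropan-2-yl on C5 (mixture of epimers at the two new CH centres) | OCC1[C@H]2C(C)=C[C@@H](O[Si](C)(C)C(C)(C)C)[C@@H]1[C@H]2C(C)CO | intermediate
14 | dialdehyde: formyl on C11 and 1-oxopropan-2-yl on C5 (epimer mixture) | O=CC1[C@H]2C(C)=C[C@@H](O[Si](C)(C)C(C)(C)C)[C@@H]1[C@H]2C(C)C=O | intermediate
15 | bis(trimethylsilyl enol ether) of 14 (enol ether geometry undefined) | C[Si](C)(C)OC=C1[C@H]2C(C)=C[C@@H](O[Si](C)(C)C(C)(C)C)[C@@H]1[C@H]2C(C)=CO[Si](C)(C)C | intermediate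
16 | 1,1,3,3-tetramethoxypropane | COC(CC(OC)OC)OC | starting material
17 | (2R,4R)-pentane-2,4-diol | C[C@@H](O)C[C@@H](C)O | starting material
18 | 2,2'-methylenebis[(4R,6R)-4,6-dimethyl-1,3-dioxane] | C[C@@H]1C[C@@H](C)OC(CC2O[C@H](C)C[C@@H](C)O2)O1 | intermediate
19 | tricyclic dialdehyde: C1 and C3 (both configured as in 27) carry (2R,4R)-4-hydroxypentan-2-yloxy groups, C11 carries CHO in place of its methyl, C4 carries CH3 and CHO (epimer mixture), C7 (R) carries OTBS | C[C@@H](O)C[C@@H](C)O[C@@H]1C[C@@H](O[C@H](C)C[C@@H](C)O)C(C)(C=O)[C@@H]2[C@H]3[C@H](O[Si](C)(C)C(C)(C)C)C=C(C)[C@@H]2[C@]31C=O | intermediate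
20 | bis(4-methylbenzenesulfonylhydrazone) of 19 | C[C@@H](O)C[C@@H](C)O[C@@H]1C[C@@H](O[C@H](C)C[C@@H](C)O)C(C)(C=NNS(=O)(=O)c4ccc(C)cc4)[C@@H]2[C@H]3[C@H](O[Si](C)(C)C(C)(C)C)C=C(C)[C@@H]2[C@]31C=NNS(=O)(=O)c1ccc(C)cc1 | intermediate
21 | (1R,3R,5S,6R,7R,10R,11R) tricycle with C4 gem-dimethyl, C11 methyl, C7 OTBS and (2R,4R)-4-hydroxypentan-2-yl ethers on O1 and O3 | C[C@@H](O)C[C@@H](C)O[C@@H]1C[C@@H](O[C@H](C)C[C@@H](C)O)C(C)(C)[C@@H]2[C@H]3[C@H](O[Si](C)(C)C(C)(C)C)C=C(C)[C@@H]2[C@]31C | intermediate
22 | bis[(2R)-4-oxopentan-2-yl] ether corresponding to 21 | CC(=O)C[C@@H](C)O[C@@H]1C[C@@H](O[C@H](C)CC(C)=O)C(C)(C)[C@@H]2[C@H]3[C@H](O[Si](C)(C)C(C)(C)C)C=C(C)[C@@H]2[C@]31C | intermediate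
23 | (1R,3R,5S,6R,7R,10R,11R)-7-silyloxy tricyclic 1,3-diol | O[C@@H]1C[C@@H](O)C(C)(C)[C@@H]2[C@H]3[C@H](O[Si](C)(C)C(C)(C)C)C=C(C)[C@@H]2[C@]31C | intermediate
24 | C1 (E)-2-methylbut-2-enoate of 23 with free C3 hydroxyl | C/C=C(\C)C(=O)O[C@@H]1C[C@@H](O)C(C)(C)[C@@H]2[C@H]3[C@H](O[Si](C)(C)C(C)(C)C)C=C(C)[C@@H]2[C@]31C | intermediate
25 | C1 tiglate C3 3-methylbut-2-enoate with C7 OTBS | C/C=C(\C)C(=O)O[C@@H]1C[C@@H](OC(=O)C=C(C)C)C(C)(C)[C@@H]2[C@H]3[C@H](O[Si](C)(C)C(C)(C)C)C=C(C)[C@@H]2[C@]31C | intermediate
26 | diester with free (7R) allylic hydroxyl | C/C=C(\C)C(=O)O[C@@H]1C[C@@H](OC(=O)C=C(C)C)C(C)(C)[C@@H]2[C@H]3[C@H](O)C=C(C)[C@@H]2[C@]31C | intermediate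
27 | CNP0277258.1, (1R,3R,5S,6R,10R,11R) by the locants above | C/C=C(\C)C(=O)O[C@@H]1C[C@@H](OC(=O)C=C(C)C)C(C)(C)[C@@H]2[C@H]3C(=O)C=C(C)[C@@H]2[C@]31C | target

**Totals and risks**

Total step count: 18. Longest linear sequence: 16 (steps 1, 3–10, 12–18).

Steps most likely to fail:

1. Step 12. What may go wrong: chain growth between molecules outrunning the seven-membered ring closure, loss of a C2 proton from the intermediate oxocarbenium ion followed by β-elimination of the first ether, ionisation of the allylic C7 silyl ether by the stoichiometric Lewis acid, or a mismatch between the chiral template and the ring framework that erodes control at C1 and C3. The fallback sets out from 15 and 16 and comes back at 23; it moves stereocontrol from the template to a later reagent-controlled reduction. Acetal exchange of 16 with benzyl alcohol gives 1,1,3,3-tetrakis(benzyloxy)propane F1. Its double acetal aldol with 15 under catalytic TMSOTf at high dilution gives the dibenzyl ether dialdehyde F2 without regard to configuration at C1 and C3. Deoxygenation as in step 13, through the bis(tosylhydrazone) F3, gives the dimethyl dibenzyl ether F4. Lithium 4,4'-di-tert-butylbiphenylide removes both benzyl groups to give the diol mixture F5, and Dess–Martin oxidation gives the 1,3-diketone F6. Reduction of both carbonyl groups with BH3·SMe2 and (S)-2-methyl-CBS-oxazaborolidine should set C1 and C3 as R and return 23.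

2. Step 6. What may go wrong: ketene dimerisation, closure in the fused bicyclo[3.2.0] sense, or a facial sense opposite to the one assumed. The fallback sets out from 8 and comes back at 11. Coupling with dimethylamine gives the N,N-dimethylamide F7. Tf2O with 2,6-di-tert-butyl-4-methylpyridine generates the vinylketeniminium ion, a stronger electrophile than the ketene, whose intramolecular [2+2] cycloaddition gives the cyclobutaniminium triflate F8. Aqueous NaHCO3 hydrolyses F8 to 11. If only the facial sense is reversed, the route is entered with the 5S enantiomer of 6.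

3. Step 15. What may go wrong: acylation of the C3 hydroxyl competing with that of C1, or migration of the tigloyl group between the two oxygens. The fallback sets out from 23 and comes back at 24 and 25. Dess–Martin oxidation of 23 gives the 1,3-diketone F6. Reduction with one equivalent of BH3·SMe2 and (S)-2-methyl-CBS-oxazaborolidine gives two separable hydroxy ketones, the C1 alcohol F9 and the C3 alcohol F10. Evans–Tishchenko reduction of F9 with (E)-2-methylbut-2-enal and catalytic SmI2 puts the tiglate on O1 and creates the anti C3 alcohol, which is 24. The same reaction of F10 with 3-methylbut-2-enal gives the C3 senecioate C1 alcohol F11, which (E)-2-methylbut-2-enoyl chloride converts into 25. Both regioisomers of the mono-reduction are thus used.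

**Further compounds**

F1 | step 12 | 1,1,3,3-tetrakis(benzyloxy)propane | C(CC(OCc1ccccc1)OCc1ccccc1)(OCc1ccccc1)OCc1ccccc1
F2 | step 12 | tricyclic dialdehyde with benzyl ethers on O1 and O3 (mixture at C1, C3 and C4) | C(c4ccccc4)OC1CC(OCc5ccccc5)C(C)(C=O)[C@@H]2[C@H]3[C@H](O[Si](C)(C)C(C)(C)C)C=C(C)[C@@H]2[C@]31C=O
F3 | step 12 | bis(4-methylbenzenesulfonylhydrazone) of F2 | C(c4ccccc4)OC1CC(OCc5ccccc5)C(C)(C=NNS(=O)(=O)c6ccc(C)cc6)[C@@H]2[C@H]3[C@H](O[Si](C)(C)C(C)(C)C)C=C(C)[C@@H]2[C@]31C=NNS(=O)(=O)c1ccc(C)cc1
F4 | step 12 | dibenzyl ether with C4 gem-dimethyl and C11 methyl (mixture at C1 and C3) | C(c4ccccc4)OC1CC(OCc5ccccc5)C(C)(C)[C@@H]2[C@H]3[C@H](O[Si](C)(C)C(C)(C)C)C=C(C)[C@@H]2[C@]31C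
F5 | step 12 | 7-silyloxy tricyclic 1,3-diol as a mixture at C1 and C3 | OC1CC(O)C(C)(C)[C@@H]2[C@H]3[C@H](O[Si](C)(C)C(C)(C)C)C=C(C)[C@@H]2[C@]31C
F6 | step 12 | 7-silyloxy tricyclic 1,3-diketone | O=C1CC(=O)C(C)(C)[C@@H]2[C@H]3[C@H](O[Si](C)(C)C(C)(C)C)C=C(C)[C@@H]2[C@]31C
F7 | step 6 | N,N-dimethylamide of 8 | CN(C)C(=O)/C=C(\C)C[C@@H](O[Si](C)(C)C(C)(C)C)/C=C/C(C)=C
F8 | step 6 | N,N-dimethyl cyclobutaniminium triflate corresponding to 11 | C[N+](C)=C1[C@H]2C(C)=C[C@@H](O[Si](C)(C)C(C)(C)C)[C@@H]1[C@H]2C(C)=C.[O-]S(=O)(=O)C(F)(F)F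
F9 | step 15 | (1R)-1-hydroxy-3-ketone | O[C@@H]1CC(=O)C(C)(C)[C@@H]2[C@H]3[C@H](O[Si](C)(C)C(C)(C)C)C=C(C)[C@@H]2[C@]31C
F10 | step 15 | (3R)-3-hydroxy-1-ketone | O=C1C[C@@H](O)C(C)(C)[C@@H]2[C@H]3[C@H](O[Si](C)(C)C(C)(C)C)C=C(C)[C@@H]2[C@]31C
F11 | step 15 | C3 3-methylbut-2-enoate with free C1 hydroxyl | O[C@@H]1C[C@@H](OC(=O)C=C(C)C)C(C)(C)[C@@H]2[C@H]3[C@H](O[Si](C)(C)C(C)(C)C)C=C(C)[C@@H]2[C@]31C
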